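The runs stem from a simulated flask on assumed constants; the scatter is artificial.

Amounts opened the meeting: the flask holds 0.10 M substrate and 1.10 equiv of partner, and the members were to say how its target runs up to 2.0 min.

| flask | substrate | partner | remark | time |
|---|---|---|---|---|
| north-west | 0.10 M | 1.1 equiv | the very flask that is asked about, followed so far |  |
| east | 0.050 M | 1.1 equiv | run made earlier |  |
| flask | 0.10 M | 1.10 equiv |  | 2.0 min |

| run | time / s | target / % |
|---|---|---|
| north-west | 25.0 | 22.7 |
| north-west | 30.0 | 24.7 |
| east | 30.0 | 14.1 |
| east | 40.0 | 17.0 |
| east | 50.0 | 19.0 |
| east | 60.0 | 21.0 |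
| east | 80.0 | 24.6 |

(scatter of a reading: 0.3 percentage points)

* when, up to 2.0 min, the flask holds most target
* the amount of target, in percent of the substrate charged, at that time

A first member pointed to the quick start of the east run: target gains 2.9 percentage points from 30.0 s to 40.0 s, but 2 points in the next equal step. She proposed to use the stretch from 40.0 s to 80.0 s, dividing its gain by the mean substrate and partner left. This gives a late second-order constant κ of 0.0538 L mol⁻¹ s⁻¹.

I turned κ into a time. The charge time τ, the inverse of κ·c_partner at the charged partner, is a pseudo-first-order lifetime of substrate: 2.82 min.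

A second member asked whether target might peak early, since the north-west run offers just two readings, with a scatter of 0.3 points. I answered that τ is longer than 2.0 min, so I put the maximum at the end. Integrating from the reading at 30.0 s with κ, and reading reacted substrate as target, I reckoned 47.1 %.

The forecast, expecting “a maximum when formation equals loss”, gave 37 % at 1.2 min.

The flask gives 42.1 % at 2.00 min, which is 5 points less than my figure.

    substrate + partner → intermediate + released group (k = 0.237 L mol⁻¹ s⁻¹)
    intermediate ⇌ target (K = 13.0, k = 0.277 s⁻¹)
    intermediate ⇌ isomer of the product A (K = 2.73, k = 0.0343 s⁻¹)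
    target ⇌ isomer of the product B (K = 0.190, k = 0.00295 s⁻¹)
    partner ⇌ dormant form (K = 1.43, k = 0.0473 s⁻¹)

The neighbouring flask changes one setting, to 4.40 equiv of partner. Its τ is 0.704 min, shorter than 2.0 min, where this flask's 2.82 min was longer. Taken as a lifetime, it leaves 5.84 % of the substrate at 2.00 min. That flask then holds 0.872 % substrate, there the limiting reagent, with partner at 31.8 % of its own charge, and its target reaches 70.0 %.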